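Molar per hour is what I want from these runs, whose readings count percent of both substrates together.

| flask | left-handed substrate | right-handed substrate | reagent | free catalyst | remark |
|---|---|---|---|---|---|
| south-west | 0.15 M | 0.15 M | 0.60 M | 17 mM | run made earlier |
| east | 0.60 M | 0.60 M | 0.60 M | 17 mM | run made earlier |
| flask | 0.30 M | 0.30 M | 0.600 M | 17 mM |  |

- south-west (time / h: left-handed product / %): 0.500: 1.6; 1.00: 1.4; 1.50: 2.5; 2.50: 3.5; 4.00: 4.8; 8.00: 6.9
- east (time / h: left-handed product / %): 1.33: 1.7; 2.50: 1.1; 4.00: 1.7; 5.00: 2.7; 6.00: 3.3; 8.00: 2.8

(standard deviation of a reading: 0.5 percentage points)

- free catalyst is single-handed; left-handed substrate and right-handed substrate are mirror images of each other, charged as a racemate, each of them at the stated concentration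
- what was read earlier has a scatter of 0.5 percentage points, one standard deviation
- no earlier run changes the charge of reagent; that part of a forecast is a guess

* apparent order in reagent when 10 % of the left-handed substrate and right-handed substrate together are converted (percent change of the rate of making left-handed product for one percent more reagent charged)

The last readings give average rates of making left-handed product of 0.00259 M h⁻¹ in the south-west run and 0.00420 M h⁻¹ in the east run, a ratio of 1.62 for 4.00 times the charge. If catalyst is shared between a free and a substrate-bound form (the resting state), rate follows s/(K+s), with s each substrate's concentration. These runs then read K, roughly given the scatter, as 0.157 M. At the flask's s = 0.30 M that makes 65.6 %, the bound share θ = s/(K+s), the fraction of catalyst held on substrate.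

Suppose reagent attacks bound catalyst, which is my assumption. If bound catalyst falls off and rebinds quickly, reagent leaves θ untouched and the order in reagent is 1. If it never falls off, the orders in substrate and reagent add to 1, so the order in reagent is θ. The flask lies between. One turn, catalyst charged over that average rate, takes about 6.57 h in the south-west run; I assume bound catalyst falls off and rebinds well within that time, and so I commit to the upper end, an order near 1.

The forecast gives 0.65, lower than my order, and its grounds are not my θ: “No run varied reagent, so this is a guess, and I take a middling value with a wide range”.

The simulation gives 1.0.

    reagent + catalyst intermediate B → free catalyst + right-handed product (k = 0.0965 M⁻¹ h⁻¹)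
    free catalyst + left-handed substrate ⇌ catalyst intermediate A (K = 0.910 M⁻¹, k = 66.9 M⁻¹ h⁻¹)
    free catalyst + right-handed substrate ⇌ catalyst intermediate B (K = 9.00 M⁻¹, k = 59.1 M⁻¹ h⁻¹)
    reagent + catalyst intermediate A → free catalyst + left-handed product (k = 7.58 M⁻¹ h⁻¹)
    reagent + free catalyst → spent catalyst (k = 0.213 M⁻¹ h⁻¹)

In the flask at 0.600 h, the earliest state to hand, catalyst intermediate A and catalyst intermediate B together held 72.3 % of the catalyst, where I had reckoned θ = 65.6 % for the charge, and at 6.00 h binding of right-handed substrate relaxed with a half-life of 1.75 min. Meanwhile reagent turned catalyst intermediate A into left-handed product, 4.43 % by 6.00 h, and spent catalyst reached 18.0 %, and at 10 % conversion, 11.8 h, catalyst intermediate B still held 46.4 % of the catalyst.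

The earlier runs and the new flask were generated by integration for an exercise; the scatter is artificial.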